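**Plan**

1. Numbering used throughout: macrocycle chain C1–C14; C1=C15 (C15 bears CH3‑17); C2, C3 = diol carbons; C4 = quaternary carbon (CH3‑18); cyclopentane = C4–C5–C6–C7–C16; C8 (=C19H2); C9 (OAc); C12 (C20H2OAc).
2. Retrosynthesis: the diol is traced to the C2 ketone (α′‑hydroxylation at C3, directed reduction). Then C1=C15 and C3–C4 are cut together: the ring C1–C2–C3–C4–C16–C15 is an isophorone‑type cyclohexenone (C2=O, methyl‑bearing C15, quaternary methyl‑bearing C4), i.e. the product of Michael addition of a methyl ketone (C3H3–C2O–C1H2) to the β‑methyl enone C4=C16–C15(=O)CH3 followed by aldol condensation.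
3. The seco compound, a cyclopentenyl methyl ketone tethered through C7–C14 to that methyl ketone, is cut at C9–C10 into an α‑methylene aldehyde (from (R)‑limonene oxide) and a dialkylzinc (from a Cu‑catalysed allylic alkylation).
4. Forward: cyclopentene first, chain joined at C9–C10, then in one operation the 13‑membered Michael ring and, transannularly, the six‑ and eleven‑membered rings.
5. Stereochemistry: C7 from limonene; C12 and C9 from ligand control; C4 from delivery of C3 along the C7 tether; C16 by equilibration to the cis‑hydrindenone; C3 by convex‑face enolate hydroxylation; C2 by hydroxyl‑directed hydride delivery.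

Key step: step 11

**Route**

Step 1
Reactants: 1 (4R)-limonene 1,2-oxide (cis/trans mixture)
Product: 3 (3R)-6-oxo-3-(prop-1-en-2-yl)heptanal, via limonene-1,2-diol 2 (not isolated)
Conditions: H5IO6, THF/H2O, 0 °C to rt
Reagents that add atoms: water, O
Why: Acid-mediated epoxide hydrolysis followed at once by periodate glycol cleavage should open both epoxide isomers to the same keto aldehyde, leaving the isopropenyl group and the non-enolisable stereocentre (later C7) untouched.

Step 2
Reactants: 3 (3R)-6-oxo-3-(prop-1-en-2-yl)heptanal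
Product: 4 (5S)-2-methyl-5-(prop-1-en-2-yl)cyclopent-1-ene-1-carbaldehyde
Conditions: piperidine, AcOH, toluene, reflux
Reagents that add atoms: none
Why: Amine-catalysed intramolecular aldol condensation, in which the enamine of the aldehyde attacks the methyl ketone (5-exo-trig) and dehydration gives the conjugated cyclopentenecarbaldehyde with the C4 methyl and the C7 stereocentre in place.

Step 3
Reactants: 4 (5S)-2-methyl-5-(prop-1-en-2-yl)cyclopent-1-ene-1-carbaldehyde
Product: 5 1-[(5S)-2-methyl-5-(prop-1-en-2-yl)cyclopent-1-en-1-yl]ethan-1-ol (both carbinol epimers)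
Conditions: MeMgBr, THF, −78 °C
Reagents that add atoms: methylmagnesium bromide, C[Mg]Br
Why: Grignard 1,2-addition to the hindered enal brings in CH3-17; the new carbinol centre is not controlled and is removed in the next step.

Step 4
Reactants: 5 1-[(5S)-2-methyl-5-(prop-1-en-2-yl)cyclopent-1-en-1-yl]ethan-1-ol
Product: 6 1-[(5S)-2-methyl-5-(prop-1-en-2-yl)cyclopent-1-en-1-yl]ethan-1-one
Conditions: MnO2, CH2Cl2, rt
Reagents that add atoms: none
Why: Selective allylic alcohol oxidation with MnO2 should give the tetrasubstituted enone (the later Michael acceptor C4=C16–C15=O) without touching the isopropenyl group.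

Step 5
Reactants: 6 1-[(5S)-2-methyl-5-(prop-1-en-2-yl)cyclopent-1-en-1-yl]ethan-1-one
Product: 7 1-[(5R)-5-(3-chloroprop-1-en-2-yl)-2-methylcyclopent-1-en-1-yl]ethan-1-one
Conditions: Ca(OCl)2, solid CO2, CH2Cl2/H2O, 0 °C
Reagents that add atoms: calcium hypochlorite (as HOCl), [Ca+2].[O-]Cl.[O-]Cl
Why: Ene-type allylic chlorination by HOCl should act only on the electron-rich 1,1-disubstituted alkene (the enone alkene is deactivated) and turn the isopropenyl group into the 2-(chloromethyl)vinyl unit C9–C8=C19.

Step 6
Reactants: 7 1-[(5R)-5-(3-chloroprop-1-en-2-yl)-2-methylcyclopent-1-en-1-yl]ethan-1-one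
Product: 8 2-[(1S)-2-acetyl-3-methylcyclopent-2-en-1-yl]prop-2-enal
Conditions: Me3NO, NaI (cat.), DMSO, rt to 40 °C
Reagents that add atoms: trimethylamine N-oxide, C[N+](C)(C)[O-]
Why: Amine N-oxide oxidation of an allylic halide (Kornblum/Ganem type), with O-alkylation of the N-oxide and loss of trimethylamine from the alkoxyammonium salt, should give the α-substituted acrolein carrying C9 as the aldehyde.

Step 7
Reactants: 9 2-(3-chloropropyl)-2-methyl-1,3-dioxolane; 10 (E)-1,4-dibromobut-2-ene
Product: 12 2-[(4R)-4-(bromomethyl)hex-5-en-1-yl]-2-methyl-1,3-dioxolane, via Grignard reagent 11 (not isolated)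
Conditions: Mg, THF, reflux; then added to 10, CuBr·SMe2 (cat.), Taniaphos (ferrocenyl diphosphine, the enantiomer that gives the (R)-bromide), CH2Cl2, −78 °C
Reagents that add atoms: none
Why: Copper-catalysed asymmetric allylic alkylation (SN2′) of the symmetric dibromide by the Grignard reagent should give the branched bromide, the chiral diphosphine setting the C12 stereocentre while the second C–Br bond survives at low temperature.

Step 8
Reactants: 12 2-[(4R)-4-(bromomethyl)hex-5-en-1-yl]-2-methyl-1,3-dioxolane
Product: 13 (2R)-2-ethenyl-5-(2-methyl-1,3-dioxolan-2-yl)pentyl acetate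
Conditions: CsOAc, DMF, 50 °C
Reagents that add atoms: caesium acetate, [Cs+].CC(=O)[O-]
Why: SN2 displacement of the primary bromide by carboxylate installs the C20 oxygen in a form that tolerates the organozinc chemistry of the next step.

Step 9
Reactants: 13 (2R)-2-ethenyl-5-(2-methyl-1,3-dioxolan-2-yl)pentyl acetate (2.4 equiv); 8 2-[(1S)-2-acetyl-3-methylcyclopent-2-en-1-yl]prop-2-enal
Product: 16 (2R)-2-{(3S)-4-[(1S)-2-acetyl-3-methylcyclopent-2-en-1-yl]-3-hydroxypent-4-en-1-yl}-5-(2-methyl-1,3-dioxolan-2-yl)pentyl acetate, via alkyldiethylborane 14 (not isolated), via dialkylzinc 15 (not isolated)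
Conditions: Et2BH, THF, 0 °C to rt; Et2Zn (neat), 0 °C, then volatiles removed in vacuo; (2S)-3-exo-(dimethylamino)isoborneol [(−)-DAIB, 5 mol%], toluene, 8, 0 °C; aqueous NH4Cl
Reagents that add atoms: none
Why: Anti-Markovnikov hydroboration of the only alkene of 13, boron–zinc exchange and amino-alcohol-catalysed 1,2-addition of the dialkylzinc to the aldehyde (the hindered ketone and the esters should not react) form C9–C10, the ligand directing the alkyl group to the Si face to give the (9S)-carbinol.

Step 10
Reactants: 16 (union alcohol, C20 acetate, dioxolane)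
Product: 18 (6R,9S)-10-[(1S)-2-acetyl-3-methylcyclopent-2-en-1-yl]-9-hydroxy-6-(hydroxymethyl)undec-10-en-2-one, via diol ketal 17 (not isolated)
Conditions: K2CO3 (cat.), MeOH, 0 °C; then 1 M HCl, THF, rt
Reagents that add atoms: water, O
Why: Base-catalysed transesterification removes the C20 acetate and acid hydrolysis of the dioxolane unveils the methyl ketone, so that the cyclisation substrate carries only hydroxyl groups that are inert to alkoxide base.

Step 11
Reactants: 18 (seco diol diketone)
Product: 21 tricyclic enone diol (C2 ketone conjugated with C1=C15; 9-OH and 20-OH free; cis-fused hydrindenone), via macrocyclic diketone 19 (not isolated), via bridged ketol 20 (not isolated)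
Conditions: KOt-Bu (0.5 equiv), t-BuOH/toluene (1:4), slow addition of 18 to a final 1 mM, 70 °C
Reagents that add atoms: none
Why: Proposed new method: under equilibrating alkoxide conditions the methyl ketone of 18 enolises at C3 and adds to C4 of the tetrasubstituted enone (13-endo-trig Michael macrocyclisation to 19), the C1 enolate of 19 attacks the C15 carbonyl across the ring (6-(enolendo)-exo-trig aldol to 20, which also closes the eleven-membered ring) and E1cB loss of water gives the tetrasubstituted enone 21, every step before the dehydration being reversible so that the sequence is pulled through its one irreversible exit. The closest known reaction type is the base-mediated Michael addition–aldol condensation of a methyl ketone with a β-methyl enone that gives isophorone-type cyclohexenones (Robinson-type annulation), here proposed for the first time in an intramolecular form whose Michael step closes a macrocycle. C4 is set by the tether: the chain carrying the nucleophile leaves C7 on one face of the flat cyclopentenyl ketone and can reach C4 only on that face, which places C3 cis to the C7–C8 bond and the C4 methyl on the opposite face. C16 is epimerisable (α to the C15 ketone in 19, γ to the enone in 21) and should settle as the cis-fused hydrindenone, the C1 and C15 centres of 20 are lost on dehydration so that all ketol isomers converge, and the E geometry of C1=C15 within the eleven-membered ring follows from its cis placement in the six-membered ring. The step needs the C3 enolate (not C1) as Michael donor and the C1→C15 aldol (not C17→C2): only the primary C3 carbon can approach the fully substituted C4, and the C1→C15 mode gives the 1,3-bridged tetrasubstituted enone whereas the alternative would give a more strained 1,4-bridged system, and since misdirected adducts can revert they should drain into 21. Slow addition at high dilution suppresses intermolecular Michael addition, and reversible addition of the C9 alkoxide to C4 or C15 should only park material temporarily.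

Step 12
Reactants: 21 (tricyclic enone diol)
Product: 22 9,20-diacetate of 21
Conditions: Ac2O, pyridine, DMAP (cat.), CH2Cl2, rt
Reagents that add atoms: acetic anhydride, CC(=O)OC(C)=O
Why: DMAP-catalysed acylation of the secondary C9 and primary C20 hydroxyl groups, the only acylable sites of 21.

Step 13
Reactants: 22 (diacetate enone)
Product: 24 (3R)-3-hydroxy derivative of 22 (3-OH on the face of the C4 methyl), via lithium enolate 23 (not isolated)
Conditions: LiN(SiMe3)2 (1.1 equiv), THF, −78 °C; then 2-(phenylsulfonyl)-3-phenyloxaziridine, −78 °C; aqueous work-up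
Reagents that add atoms: 2-(phenylsulfonyl)-3-phenyloxaziridine, O=S(=O)(N1OC1c1ccccc1)c1ccccc1
Why: Kinetic deprotonation can occur only at C3 (the α′ position; C1 carries no hydrogen), and oxygen transfer from the N-sulfonyloxaziridine (enolate hydroxylation) should take place on the convex face of the cis-hydrindenone, anti to the macrocyclic bridge, giving the equatorial 3-OH cis to the C4 methyl, which should also be the more stable epimer.

Step 14
Reactants: 24 (α′-hydroxy enone)
Product: 25 CNP0193272.1, the (2R,3R,4S,7R,9S,12R,16S) 9,20-diacetoxy-2,3-diol (target)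
Conditions: Me4NBH(OAc)3, MeCN/AcOH (1:1), −20 °C
Reagents that add atoms: none
Why: Hydroxyl-directed reduction, in which the C3–OH exchanges onto boron and delivers hydride intramolecularly to the same face of the C2 carbonyl (1,2-reduction only), should give the 2,3-trans diol without touching the acetates or the alkenes.

**Compound list**

1 | (4R)-limonene 1,2-oxide, (4R)-1-methyl-4-(prop-1-en-2-yl)-7-oxabicyclo[4.1.0]heptane, cis/trans mixture | CC12OC1C[C@@H](CC2)C(=C)C | starting material
2 | (4R)-1-methyl-4-(prop-1-en-2-yl)cyclohexane-1,2-diol | CC(=C)[C@@H]1CCC(C)(O)C(O)C1 | intermediate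
3 | (3R)-6-oxo-3-(prop-1-en-2-yl)heptanal | CC(=O)CC[C@H](CC=O)C(=C)C | intermediate
4 | (5S)-2-methyl-5-(prop-1-en-2-yl)cyclopent-1-ene-1-carbaldehyde | O=CC1=C(C)CC[C@H]1C(C)=C | intermediate
5 | 1-[(5S)-2-methyl-5-(prop-1-en-2-yl)cyclopent-1-en-1-yl]ethan-1-ol, both carbinol epimers | CC(O)C1=C(C)CC[C@H]1C(C)=C | intermediate
6 | 1-[(5S)-2-methyl-5-(prop-1-en-2-yl)cyclopent-1-en-1-yl]ethan-1-one | CC(=O)C1=C(C)CC[C@H]1C(C)=C | intermediate
7 | 1-[(5R)-5-(3-chloroprop-1-en-2-yl)-2-methylcyclopent-1-en-1-yl]ethan-1-one | CC(=O)C1=C(C)CC[C@H]1C(=C)CCl | intermediate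
8 | 2-[(1S)-2-acetyl-3-methylcyclopent-2-en-1-yl]prop-2-enal | CC(=O)C1=C(C)CC[C@H]1C(=C)C=O | intermediate
9 | 2-(3-chloropropyl)-2-methyl-1,3-dioxolane | CC1(CCCCl)OCCO1 | starting material
10 | (E)-1,4-dibromobut-2-ene | BrC/C=C/CBr | starting material
11 | [3-(2-methyl-1,3-dioxolan-2-yl)propyl]magnesium chloride | CC1(CCC[Mg]Cl)OCCO1 | intermediate
12 | 2-[(4R)-4-(bromomethyl)hex-5-en-1-yl]-2-methyl-1,3-dioxolane | C=C[C@H](CBr)CCCC1(C)OCCO1 | intermediate
13 | (2R)-2-ethenyl-5-(2-methyl-1,3-dioxolan-2-yl)pentyl acetate | C=C[C@H](COC(C)=O)CCCC1(C)OCCO1 | intermediate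
14 | diethyl[3-(acetoxymethyl)-6-(2-methyl-1,3-dioxolan-2-yl)hexyl]borane, branching carbon configured as in 13 | CCB(CC)CC[C@H](COC(C)=O)CCCC1(C)OCCO1 | intermediate
15 | bis[3-(acetoxymethyl)-6-(2-methyl-1,3-dioxolan-2-yl)hexyl]zinc, branching carbons configured as in 13 | [Zn](CC[C@H](COC(C)=O)CCCC1(C)OCCO1)CC[C@H](COC(C)=O)CCCC1(C)OCCO1 | intermediate
16 | (2R)-2-{(3S)-4-[(1S)-2-acetyl-3-methylcyclopent-2-en-1-yl]-3-hydroxypent-4-en-1-yl}-5-(2-methyl-1,3-dioxolan-2-yl)pentyl acetate | CC(=O)C1=C(C)CC[C@H]1C(=C)[C@@H](O)CC[C@H](COC(C)=O)CCCC2(C)OCCO2 | intermediate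
17 | (2R)-2-{(3S)-4-[(1S)-2-acetyl-3-methylcyclopent-2-en-1-yl]-3-hydroxypent-4-en-1-yl}-5-(2-methyl-1,3-dioxolan-2-yl)pentan-1-ol | CC(=O)C1=C(C)CC[C@H]1C(=C)[C@@H](O)CC[C@H](CO)CCCC2(C)OCCO2 | intermediate
18 | (6R,9S)-10-[(1S)-2-acetyl-3-methylcyclopent-2-en-1-yl]-9-hydroxy-6-(hydroxymethyl)undec-10-en-2-one | CC(=O)C1=C(C)CC[C@H]1C(=C)[C@@H](O)CC[C@H](CO)CCCC(C)=O | intermediate
19 | macrocyclic 1,5-diketone: C3–C4 bond formed, 13-membered ring bridging C4 and C7 of the cyclopentane, C3 cis to the C7–C8 bond, C16 epimers, 9-OH and 20-OH free | C=C1[C@@H](O)CC[C@H](CO)CCCC(=O)C[C@@]2(C)CC[C@@H]1C2C(C)=O | intermediate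
20 | bridged ketol: C1–C15 bond formed, tertiary C15–OH, C2 ketone, epimers at C1, C15 and C16 | C=C1[C@@H](O)CC[C@H](CO)CCC2C(=O)C[C@@]3(C)CC[C@@H]1C3C2(C)O | intermediate
21 | tricyclic enone diol: C2 ketone conjugated with C1=C15, (9S)-OH, (12R)-CH2OH, cis-hydrindenone with C16–H, C4–CH3 and C7–H on one face | C=C1[C@@H](O)CC[C@H](CO)CCC2=C(C)[C@@H]3[C@H]1CC[C@]3(C)CC2=O | intermediate
22 | 9,20-diacetate of 21 | C=C1[C@@H](OC(C)=O)CC[C@H](COC(C)=O)CCC2=C(C)[C@@H]3[C@H]1CC[C@]3(C)CC2=O | intermediate
23 | lithium C2(O)=C3 enolate of 22 | C=C1[C@@H](OC(C)=O)CC[C@H](COC(C)=O)CCC2=C(C)[C@@H]3[C@H]1CC[C@]3(C)C=C2O[Li] | intermediate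
24 | (3R)-3-hydroxy-2-ketone: 22 with 3-OH on the face of the C4 methyl | C=C1[C@@H](OC(C)=O)CC[C@H](COC(C)=O)CCC2=C(C)[C@@H]3[C@H]1CC[C@]3(C)[C@@H](O)C2=O | intermediate
25 | CNP0193272.1, (2R,3R,4S,7R,9S,12R,16S)-9,20-diacetoxy-2,3-diol in the numbering above | C=C1[C@@H](OC(C)=O)CC[C@H](COC(C)=O)CCC2=C(C)[C@@H]3[C@H]1CC[C@]3(C)[C@@H](O)[C@@H]2O | target

**Count and risks**

Total steps: 14. Longest linear sequence: 12 (steps 1–6 and 9–14); steps 7–8 form the side branch.

Steps most likely to fail:

1. Step 11 (Proposed new method). The macrocyclic Michael addition at the fully substituted C4 may not compete with reversion, with oligomerisation, or with parking of the enone as C9–O adducts; the aldol may also take the C17→C2 course. Fallback (known reactions, stepwise, sets out from 18 and comes back at 21): 18 is condensed with pyrrolidine (4 Å molecular sieves, toluene, 60 °C) to the less substituted pyrrolidine enamine of the C2 ketone F1; the hindered conjugated C15 ketone should not condense. F1 is heated at high dilution in dioxane so that the enamine adds to C4 (Stork enamine Michael addition) to give the pyrrolidine enamine of the macrocyclic diketone F2. Aqueous AcOH/NaOAc hydrolyses F2 to 19, which is now isolated. 19 is then cyclodehydrated in a separate operation (piperidine, AcOH, toluene, reflux; amine-catalysed aldol condensation) to 21.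

2. Step 13. The oxaziridine may attack the enolate on the wrong face, or the liberated sulfonimine may add to the enolate. Fallback (sets out from 22 and comes back at 24): radical α′-acyloxylation of the enone with Mn(OAc)3·2H2O and chloroacetic acid in benzene at reflux gives the α′-chloroacetoxy enone F3. As an ester it can be equilibrated at C3 with DBU to the equatorial epimer without α-ketol shift. The chloroacetate is then removed selectively in the presence of the two acetates with thiourea/NaHCO3 in EtOH to give 24.

3. Step 6. Displacement of the allylic chloride may be sluggish, and the liberated trimethylamine may trigger oligomerisation of the α-substituted acrolein. Fallback (sets out from 6 and comes back at 8, bypassing steps 5 and 6): allylic oxidation of the isopropenyl methyl group of 6 with SeO2 (cat.)/t-BuOOH in CH2Cl2 gives 1-[(5S)-5-(3-hydroxyprop-1-en-2-yl)-2-methylcyclopent-1-en-1-yl]ethan-1-one F4. MnO2 in CH2Cl2 then oxidises F4 to 8 under neutral conditions.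

**Further compounds**

F1 | step 11 | pyrrolidine enamine (C2=C3 isomer) of the C2 ketone of 18 | CC(=O)C1=C(C)CC[C@H]1C(=C)[C@@H](O)CC[C@H](CO)CCCC(=C)N2CCCC2
F2 | step 11 | pyrrolidine enamine of macrocyclic diketone 19 | C=C1[C@@H](O)CC[C@H](CO)CCC=C(N2CCCC2)C[C@@]3(C)CC[C@@H]1C3C(C)=O
F3 | step 13 | 3-chloroacetoxy derivative of 22, C3 configured as in 24 | C=C1[C@@H](OC(C)=O)CC[C@H](COC(C)=O)CCC2=C(C)[C@@H]3[C@H]1CC[C@]3(C)[C@@H](OC(=O)CCl)C2=O
F4 | step 6 | 1-[(5S)-5-(3-hydroxyprop-1-en-2-yl)-2-methylcyclopent-1-en-1-yl]ethan-1-one | CC(=O)C1=C(C)CC[C@H]1C(=C)CO
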